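**Retrosynthetic overview**
1. (+)-Neoolivil 10 ⇐ debenzylation and ester reduction of the all-trans tetrahydrofuran-3,4-diester 8.
2. The tetrahydrofuran (the only ring made, formed in step 3) ⇐ SN1 cyclo-etherification of the C2-symmetric bis(β-silyloxy) succinate 7, giving the C2–O–C5 ether.
3. 7 ⇐ methanolysis and esterification of trans-anhydride 5 ⇐ both aryl-carbinol C–C bonds and all four stereocentres from one catalytic asymmetric double Mukaiyama aldol of 2,5-bis(silyloxy)furan 2 with two O-benzylvanillin 3.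
4. 2 ⇐ succinic anhydride 1 (its ring is kept through the aldol to enforce the trans relationship, then opened).

Assumption: the given SMILES, the all-trans (2R,3S,4S,5R) isomer, defines the target; 1 and 3 are bought. Ar = 4-(benzyloxy)-3-methoxyphenyl; TBS = tert-butyldimethylsilyl.

**Step 1**
Reactants: 1 succinic anhydride
Product: 2 2,5-bis(tert-butyldimethylsilyloxy)furan
Conditions: TBSOTf (2.2 equiv), Et3N (3 equiv), CH2Cl2, 0 °C → rt
Reagents that add atoms: tert-butyldimethylsilyl trifluoromethanesulfonate, CC(C)(C)[Si](C)(C)OS(=O)(=O)C(F)(F)F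
Why: Double soft enolisation/O-silylation of the anhydride, driven by aromatisation to the furan; no stereocentre is formed.

**Step 2**
Reactants: 2 2,5-bis(tert-butyldimethylsilyloxy)furan; 3 4-(benzyloxy)-3-methoxybenzaldehyde (2.1 equiv)
Product: 7 dimethyl (2R,3R)-2,3-bis{(R)-Ar[(tert-butyldimethylsilyl)oxy]methyl}butanedioate, via mono-adduct (3R)-3-{(R)-Ar(TBSO)methyl}-5-(TBSO)furan-2(3H)-one 4 (not isolated), via trans-anhydride (3R,4R)-3,4-bis{(R)-Ar(TBSO)methyl}dihydrofuran-2,5-dione 5 (not isolated), via half-ester (2R,3R)-2,3-bis{(R)-Ar(TBSO)methyl}-4-methoxy-4-oxobutanoic acid 6 (not isolated)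
Conditions: chiral IDPi acid (2 mol %, enantiomer giving Re-face addition), PhMe, −78 → −40 °C; then 2,6-lutidine (5 mol %), MeOH, 45 °C; then TMSCHN2, PhMe–MeOH, 0 °C
Reagents that add atoms: methanol, CO; trimethylsilyldiazomethane, C[Si](C)(C)C=[N+]=[N-]
Why: Proposed new method: a catalytic asymmetric double Mukaiyama aldol in which 2 acts as a 2,3-dianion equivalent of succinic anhydride. The confined imidodiphosphorimidate acid is silylated by 2 to a chiral silylium ion pair that activates 3 as a silyloxocarbenium ion. C3 of 2 adds to the aldehyde Re face through an open antiperiplanar transition state with the aryl group over the small ring C–H, which sets the (R)-carbinol and the adjacent ring carbon. Silyl transfer gives 4, whose remaining acyloxy silyl ketene acetal adds to a second activated aldehyde anti to the existing side chain; this ring-enforced trans addition is matched with catalyst control and gives C2-symmetric 5. Methanolysis of the symmetric anhydride has no regiochemical issue, and TMSCHN2 esterifies acid 6 under neutral conditions. The closest known reaction types are the chiral disulfonimide/IDPi-catalysed Mukaiyama aldol of silyl ketene acetals with aromatic aldehydes and the TiCl4-promoted racemic addition of 2,5-bis(trimethylsilyloxy)furan to aldehydes giving paraconic acids.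

**Step 3**
Reactants: 7 dimethyl (2R,3R)-2,3-bis{(R)-Ar(TBSO)methyl}butanedioate
Product: 8 dimethyl (2R,3R,4R,5R)-2,5-bis[4-(benzyloxy)-3-methoxyphenyl]tetrahydrofuran-3,4-dicarboxylate (all-trans)
Conditions: TBSOTf (10 mol %), CH2Cl2, −40 → 0 °C
Reagents that add atoms: none
Why: SN1 cyclo-etherification: silyl triflate ionises one electron-rich benzylic silyl ether, the other silyl ether oxygen closes the five-membered ring and loses its silyl group to regenerate the catalyst. The ionised carbon recloses trans to its neighbouring ester (the thermodynamic all-trans ring) and the other three centres are untouched.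

**Step 4**
Reactants: 8 dimethyl (2R,3R,4R,5R)-2,5-diaryl-tetrahydrofuran-3,4-dicarboxylate
Product: 9 [(2R,3S,4S,5R)-2,5-bis[4-(benzyloxy)-3-methoxyphenyl]tetrahydrofuran-3,4-diyl]dimethanol
Conditions: LiAlH4, THF, 0 °C
Reagents that add atoms: none
Why: Hydride reduction of both esters to primary alcohols; no stereocentre is touched (the descriptor change at C3/C4 is only a CIP priority change).

**Step 5**
Reactants: 9 [(2R,3S,4S,5R)-2,5-bis[4-(benzyloxy)-3-methoxyphenyl]tetrahydrofuran-3,4-diyl]dimethanol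
Product: 10 (+)-neoolivil, [(2R,3S,4S,5R)-2,5-bis(4-hydroxy-3-methoxyphenyl)tetrahydrofuran-3,4-diyl]dimethanol
Conditions: H2 (1 atm), 10 % Pd/C, EtOAc–MeOH, rt, monitored and stopped at full debenzylation
Reagents that add atoms: none
Why: Hydrogenolysis of the two aryl benzyl ethers, which cleave faster than the dialkyl benzylic C–O bonds of the ring; no stereocentre is affected.

**Compound list**
1 | succinic anhydride | O=C1CCC(=O)O1 | starting material
2 | 2,5-bis(tert-butyldimethylsilyloxy)furan | CC(C)(C)[Si](C)(C)Oc1ccc(O[Si](C)(C)C(C)(C)C)o1 | intermediate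
3 | 4-(benzyloxy)-3-methoxybenzaldehyde | COc1cc(C=O)ccc1OCc1ccccc1 | starting material
4 | (3R)-3-{(R)-Ar(TBSO)methyl}-5-(TBSO)furan-2(3H)-one | COc1cc(ccc1OCc1ccccc1)[C@@H]([C@@H]1C(=O)OC(O[Si](C)(C)C(C)(C)C)=C1)O[Si](C)(C)C(C)(C)C | intermediate
5 | (3R,4R)-3,4-bis{(R)-Ar(TBSO)methyl}dihydrofuran-2,5-dione | COc1cc(ccc1OCc1ccccc1)[C@@H]([C@@H]1C(=O)OC(=O)[C@H]1[C@@H](O[Si](C)(C)C(C)(C)C)c1ccc(OCc2ccccc2)c(OC)c1)O[Si](C)(C)C(C)(C)C | intermediate
6 | (2R,3R)-2,3-bis{(R)-Ar(TBSO)methyl}-4-methoxy-4-oxobutanoic acid | COc1cc(ccc1OCc1ccccc1)[C@@H]([C@H](C(=O)OC)[C@@H](C(=O)O)[C@@H](O[Si](C)(C)C(C)(C)C)c1ccc(OCc2ccccc2)c(OC)c1)O[Si](C)(C)C(C)(C)C | intermediate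
7 | dimethyl (2R,3R)-2,3-bis{(R)-Ar(TBSO)methyl}butanedioate | COc1cc(ccc1OCc1ccccc1)[C@@H]([C@H](C(=O)OC)[C@@H](C(=O)OC)[C@@H](O[Si](C)(C)C(C)(C)C)c1ccc(OCc2ccccc2)c(OC)c1)O[Si](C)(C)C(C)(C)C | intermediate
8 | dimethyl (2R,3R,4R,5R)-2,5-bis[4-(benzyloxy)-3-methoxyphenyl]tetrahydrofuran-3,4-dicarboxylate | COc1cc(ccc1OCc1ccccc1)[C@@H]1O[C@@H](c2ccc(OCc3ccccc3)c(OC)c2)[C@H](C(=O)OC)[C@H]1C(=O)OC | intermediate
9 | [(2R,3S,4S,5R)-2,5-bis[4-(benzyloxy)-3-methoxyphenyl]tetrahydrofuran-3,4-diyl]dimethanol | COc1cc(ccc1OCc1ccccc1)[C@@H]1O[C@@H](c2ccc(OCc3ccccc3)c(OC)c2)[C@H](CO)[C@H]1CO | intermediate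
10 | (+)-neoolivil | COc1cc([C@@H]2O[C@@H](c3ccc(O)c(OC)c3)[C@H](CO)[C@H]2CO)ccc1O | target

**Total step count:** 5. **Longest linear sequence:** 5 (1 → 2 → 7 → 8 → 9 → 10).

**Three steps most likely to fail**

Step 2 (the proposed new reaction). The risks are sluggish second addition (the acyloxy ketene acetal in 4 is less nucleophilic than 2) and imperfect syn/anti selectivity. Minor diastereomers of 7 must be removed by chromatography before step 3, because after the acid step they would converge on the wrong series. The fallback uses known chemistry, sets out from 3 and comes back at 9. D-Proline-catalysed anti cross-aldol of 3 with methyl 4-oxobutanoate gives methyl (3R,4S)-3-formyl-4-hydroxy-4-Ar-butanoate F1. NaBH4 in the same flask gives methyl (3S,4S)-4-hydroxy-3-(hydroxymethyl)-4-Ar-butanoate F2, which lactonises on acidic work-up to (S)-4-[(S)-Ar(hydroxy)methyl]dihydrofuran-2(3H)-one F3; the ring stereocentre is now set by the catalyst. Dianion formation (LDA, 2.2 equiv, −78 °C) and aldol with a second 3 places the new arm trans to the first and gives the trans-lactone diol (3R,4S)-3-[Ar(hydroxy)methyl]-4-[(S)-Ar(hydroxy)methyl]dihydrofuran-2(3H)-one F4 as a mixture of carbinol epimers. LiAlH4 gives the tetraol (2S,3S)-2-[(S)-Ar(hydroxy)methyl]-3-[Ar(hydroxy)methyl]butane-1,4-diol F5. PivCl/pyridine at 0 °C caps the two primary alcohols to give the dipivalate F6. Catalytic BF3·OEt2 in CH2Cl2 then closes the benzylic ether by reversible SN1 etherification; both benzylic centres settle trans to the fixed C3/C4 substituents, giving the all-trans tetrahydrofuran dipivalate F7. LiAlH4 removes the pivalates and delivers 9.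

Step 3. The benzylic cation sits next to an ester, so E1 loss to the arylidene succinate, ester participation (lactone formation) or Friedel–Crafts closure to an aryltetralin may compete. The fallback sets out from 7 and comes back at 9, closing the ring at the alcohol oxidation level. LiAlH4 reduces 7 to (2S,3S)-2,3-bis{(R)-Ar(TBSO)methyl}butane-1,4-diol F8. Ac2O/pyridine gives the diacetate F9. The same silyl-triflate-catalysed ionisation (or BF3·OEt2), now free of the electron-withdrawing and lactonising ester, gives the all-trans tetrahydrofuran diacetate F10. K2CO3/MeOH removes the acetates to give 9.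

Step 5. The free-phenol product has p-hydroxybenzylic ring C–O bonds that can be hydrogenolysed on over-reaction. The fallback sets out from 8 and comes back at 10, with the order inverted. Hydrogenolysis of 8, where the ring C–O bonds are deactivated by the flanking esters, gives dimethyl (2R,3R,4R,5R)-2,5-bis(4-hydroxy-3-methoxyphenyl)tetrahydrofuran-3,4-dicarboxylate F11. LiAlH4 (excess, THF, 0 °C → rt) then reduces the esters to give 10.

**Further compounds**
F1 | step 2 | methyl (3R,4S)-3-formyl-4-hydroxy-4-[4-(benzyloxy)-3-methoxyphenyl]butanoate | COC(=O)C[C@@H](C=O)[C@H](O)c1ccc(OCc2ccccc2)c(OC)c1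
F2 | step 2 | methyl (3S,4S)-4-hydroxy-3-(hydroxymethyl)-4-[4-(benzyloxy)-3-methoxyphenyl]butanoate | COC(=O)C[C@@H](CO)[C@H](O)c1ccc(OCc2ccccc2)c(OC)c1
F3 | step 2 | (S)-4-{(S)-[4-(benzyloxy)-3-methoxyphenyl](hydroxy)methyl}dihydrofuran-2(3H)-one | COc1cc(ccc1OCc1ccccc1)[C@@H](O)[C@H]1CC(=O)OC1
F4 | step 2 | (3R,4S)-3-{[4-(benzyloxy)-3-methoxyphenyl](hydroxy)methyl}-4-{(S)-[4-(benzyloxy)-3-methoxyphenyl](hydroxy)methyl}dihydrofuran-2(3H)-one (carbinol epimers on the C3 arm) | COc1cc(ccc1OCc1ccccc1)[C@@H](O)[C@H]1[C@@H](C(=O)OC1)C(O)c1ccc(OCc2ccccc2)c(OC)c1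
F5 | step 2 | (2S,3S)-2-{(S)-[4-(benzyloxy)-3-methoxyphenyl](hydroxy)methyl}-3-{[4-(benzyloxy)-3-methoxyphenyl](hydroxy)methyl}butane-1,4-diol | COc1cc(ccc1OCc1ccccc1)[C@@H](O)[C@H](CO)[C@@H](CO)C(O)c1ccc(OCc2ccccc2)c(OC)c1
F6 | step 2 | 1,4-dipivalate of F5 | COc1cc(ccc1OCc1ccccc1)[C@@H](O)[C@H](COC(=O)C(C)(C)C)[C@@H](COC(=O)C(C)(C)C)C(O)c1ccc(OCc2ccccc2)c(OC)c1
F7 | step 2 | [(2R,3S,4S,5R)-2,5-bis[4-(benzyloxy)-3-methoxyphenyl]tetrahydrofuran-3,4-diyl]bis(methylene) bis(2,2-dimethylpropanoate) | COc1cc(ccc1OCc1ccccc1)[C@@H]1O[C@@H](c2ccc(OCc3ccccc3)c(OC)c2)[C@H](COC(=O)C(C)(C)C)[C@H]1COC(=O)C(C)(C)C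
F8 | step 3 | (2S,3S)-2,3-bis{(R)-[4-(benzyloxy)-3-methoxyphenyl][(tert-butyldimethylsilyl)oxy]methyl}butane-1,4-diol | COc1cc(ccc1OCc1ccccc1)[C@@H]([C@H](CO)[C@@H](CO)[C@@H](O[Si](C)(C)C(C)(C)C)c1ccc(OCc2ccccc2)c(OC)c1)O[Si](C)(C)C(C)(C)C
F9 | step 3 | (2S,3S)-2,3-bis{(R)-[4-(benzyloxy)-3-methoxyphenyl][(tert-butyldimethylsilyl)oxy]methyl}butane-1,4-diyl diacetate | COc1cc(ccc1OCc1ccccc1)[C@@H]([C@H](COC(C)=O)[C@@H](COC(C)=O)[C@@H](O[Si](C)(C)C(C)(C)C)c1ccc(OCc2ccccc2)c(OC)c1)O[Si](C)(C)C(C)(C)C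
F10 | step 3 | [(2R,3S,4S,5R)-2,5-bis[4-(benzyloxy)-3-methoxyphenyl]tetrahydrofuran-3,4-diyl]bis(methylene) diacetate | COc1cc(ccc1OCc1ccccc1)[C@@H]1O[C@@H](c2ccc(OCc3ccccc3)c(OC)c2)[C@H](COC(C)=O)[C@H]1COC(C)=O
F11 | step 5 | dimethyl (2R,3R,4R,5R)-2,5-bis(4-hydroxy-3-methoxyphenyl)tetrahydrofuran-3,4-dicarboxylate | COc1cc(ccc1O)[C@@H]1O[C@@H](c2ccc(O)c(OC)c2)[C@H](C(=O)OC)[C@H]1C(=O)OC
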